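**Plan**

- Cuts: the two palmitate C–O bonds; the C11=C12 and C11'=C12' double bonds (two Wittig reactions on a C10 trienedial); then, in a single C15 dienoate that serves both halves, C9=C10 (olefination) and C6–C7 (Heck coupling), back to an enol triflate made from ketoisophorone.
- Enabling feature: in the ε-ring the unit C3'(O)–C4'=C5'(CH3)–C6'(H) has H6' separated from C4' only by C5' and lying on the ring face of the C3' oxygen. This is what a C4' diazene on a 3-oxygenated β-ring (C5=C6 alkene) leaves after a retro-ene shift, and the same β-ring can direct the 5,6-epoxide of the other end through its homoallylic C3 hydroxyl.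
- Forward order: the six-membered ring is bought; the chain is attached at C6–C7, then C9=C10; the C15 ester branches into the ε-ring ester (1,3-transposition) and the epoxide ring (directed epoxidation); the polyene is joined at C11'=C12', then at C11=C12; desilylation and double palmitoylation finish.
- Stereochemistry: one catalyst-controlled ketone reduction sets the ring carbinol, which is C3' as made and C3 after one Mitsunobu inversion. C6' comes from suprafacial hydrogen delivery by the C4' diazene, which sits cis to O3' because axial hydride reduction gives the trans alcohol and the Mitsunobu displacement inverts it. C5 and C6 come from epoxidation on the face of the C3 hydroxyl before that inversion.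

Key step: step 9

Assumption: carotenoid locants are used throughout (ring atoms C1–C6 of the shared ester become C1'–C6' on the ε branch), and the (R,R) catalyst antipode is taken to give the R carbinol in step 1 by the usual alkenyl-versus-alkyl ketone model; if the optical rotation of the product shows the other sense, the mirror-image ligand is used.

**Route**

Step 1
Reactants: 1 ketoisophorone (2,6,6-trimethylcyclohex-2-ene-1,4-dione)
Product: 2 (4R)-4-hydroxy-2,6,6-trimethylcyclohex-2-en-1-one
Conditions: RuCl[(R,R)-TsDPEN](p-cymene) (1 mol %), i-PrOH, rt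
Reagents that add atoms: none
Why: Asymmetric transfer hydrogenation reduces only the C4 carbonyl, because the C1 carbonyl is shielded by the gem-dimethyl carbon and the methyl-bearing alkene carbon, and the ligand's discrimination between the alkenyl and methylene flanks of C4 sets the carbinol as R, the only stereocentre brought in from outside.

Step 2
Reactants: 2 (4R)-4-hydroxy-2,6,6-trimethylcyclohex-2-en-1-one
Product: 3 (4R)-4-(tert-butyldimethylsilyloxy)-2,6,6-trimethylcyclohex-2-en-1-one
Conditions: TBSCl, imidazole, DMF, rt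
Reagents that add atoms: tert-butyldimethylsilyl chloride, CC(C)(C)[Si](C)(C)Cl
Why: Imidazole-promoted silylation of a secondary alcohol is routine, and this silyl ether is chosen because it survives enolate, palladium, hydride and Mitsunobu conditions and cannot act as a neighbouring group later at C4.

Step 3
Reactants: 3 (4R)-4-(tert-butyldimethylsilyloxy)-2,6,6-trimethylcyclohex-2-en-1-one
Product: 4 (4S)-4-(tert-butyldimethylsilyloxy)-2,2,6-trimethylcyclohexan-1-one (both epimers at C6)
Conditions: H2 (1 atm), 10% Pd/C, EtOAc, rt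
Reagents that add atoms: none
Why: Heterogeneous hydrogenation saturates the enone C=C under neutral conditions without touching the silyl ether, and the epimer mixture at the new methyl-bearing carbon is harmless because that carbon becomes trigonal again in step 4.

Step 4
Reactants: 4 (4S)-4-(tert-butyldimethylsilyloxy)-2,2,6-trimethylcyclohexan-1-one
Product: 5 (4S)-4-(tert-butyldimethylsilyloxy)-2,6,6-trimethylcyclohex-1-en-1-yl trifluoromethanesulfonate
Conditions: KN(SiMe3)2, THF, −78 °C; PhNTf2, −78 to 0 °C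
Reagents that add atoms: N-phenylbis(trifluoromethanesulfonimide), O=S(=O)(N(c1ccccc1)S(=O)(=O)C(F)(F)F)C(F)(F)F
Why: Only the methyl-bearing α-carbon carries a hydrogen, so enolisation is regiospecific and O-sulfonylation of the enolate gives the tetrasubstituted enol triflate from both epimers (enol triflate formation).

Step 5
Reactants: 5 enol triflate; 6 methyl vinyl ketone (but-3-en-2-one, 3 equiv)
Product: 7 (3E)-4-[(4S)-4-(tert-butyldimethylsilyloxy)-2,6,6-trimethylcyclohex-1-en-1-yl]but-3-en-2-one, the (3S)-3-silyloxy-β-ionone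
Conditions: Pd(OAc)2 (5 mol %), PPh3 (10 mol %), Et3N, DMF, 70 °C
Reagents that add atoms: none
Why: Heck reaction: oxidative addition of the vinyl triflate to zerovalent palladium, insertion of the enone at its unsubstituted terminus and syn β-hydride elimination form the C6–C7 bond and give the 7E dienone.

Step 6
Reactants: 7 (3S)-3-silyloxy-β-ionone; 8 triethyl phosphonoacetate
Product: 9 ethyl (2E,4E)-5-[(4S)-4-(tert-butyldimethylsilyloxy)-2,6,6-trimethylcyclohex-1-en-1-yl]-3-methylpenta-2,4-dienoate (shared C15 ester)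
Conditions: NaH, THF, 0 °C to rt
Reagents that add atoms: none
Why: Horner–Wadsworth–Emmons olefination of the methyl ketone with the stabilised phosphonate anion forms C9=C10 mainly as the E trisubstituted enoate, and the minor 9Z isomer is removed by chromatography.

Step 7
Reactants: 9 shared C15 ester
Product: 10 ethyl (2E,4E)-5-[(4R)-4-(tert-butyldimethylsilyloxy)-2,6,6-trimethyl-3-oxocyclohex-1-en-1-yl]-3-methylpenta-2,4-dienoate (4-oxo ester)
Conditions: t-BuOOH (70% in H2O), Rh2(cap)4 (dirhodium tetrakis(caprolactamate), 1 mol %), K2CO3, CH2Cl2, rt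
Reagents that add atoms: tert-butyl hydroperoxide, CC(C)(C)OO
Why: Catalytic allylic C–H oxidation by tert-butylperoxyl radicals should select the ring C4 methylene, the only secondary allylic position and the one whose radical is delocalised over the whole trienoate, while the chain methyl groups are primary and the ester-deactivated alkenes resist attack.

Step 8
Reactants: 10 4-oxo ester
Product: 11 ethyl (2E,4E)-5-[(3R,4R)-4-(tert-butyldimethylsilyloxy)-3-hydroxy-2,6,6-trimethylcyclohex-1-en-1-yl]-3-methylpenta-2,4-dienoate (3,4-trans alcohol)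
Conditions: NaBH4, CeCl3·7H2O, MeOH, −78 to −40 °C
Reagents that add atoms: none
Why: Luche reduction gives clean 1,2-addition, and hydride should add axially to the half-chair in which the C3 silyloxy group is pseudo-equatorial (an axial one would clash with the syn-axial C1 methyl), that is on the ring face of the C3 oxygen, so the new hydroxyl ends up trans to it (4R); any cis epimer is separated and returned to 10 with MnO2.

Step 9
Reactants: 11 3,4-trans alcohol
Product: 14 ethyl (2E,4E)-5-[(1R,4R)-4-(tert-butyldimethylsilyloxy)-2,6,6-trimethylcyclohex-2-en-1-yl]-3-methylpenta-2,4-dienoate (ε-ring C15 ester), via sulfonylhydrazine 12 (not isolated), via allylic diazene 13 (not isolated)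
Conditions: 2-nitrobenzenesulfonyl hydrazide, PPh3, DEAD, N-methylmorpholine, −30 °C, then rt
Reagents that add atoms: none
Why: The alcohol is activated as its oxyphosphonium salt and the acidic sulfonamide N–H of the hydrazide displaces it at C4 with inversion (Mitsunobu reaction) to give 12; on warming, 12 loses 2-nitrobenzenesulfinic acid to the monoalkyl diazene 13, which hands its N–H hydrogen to C6 through a six-membered retro-ene transition state as the C4–N bond breaks, N2 departs and the double bond moves from C5=C6 to C4=C5. The closest known reaction type is the reductive 1,3-transposition of allylic alcohols through arenesulfonyl hydrazide Mitsunobu adducts and allylic diazenes. No ring is closed; the β-ring becomes the ε-ring. The new C6 stereocentre is controlled by the C4 carbinol: inversion places nitrogen cis to the C3 silyloxy group and the hydrogen transfer is suprafacial, so H6 arrives on the face of the C3 oxygen and the dienoate chain is pushed trans to it (6R). The step needs SN2 displacement rather than SN2' attack, ionisation or elimination, and kinetic formation of the deconjugated alkene: C6 is fully substituted, the ester-terminated triene disfavours an allyl cation, H3 is cis to the leaving group so anti elimination is unavailable, and loss of N2 is irreversible so the ε alkene cannot revert to the conjugated β isomer. The reactive diazene conformer has the C4–N bond pseudo-axial with the neighbouring silyloxy group equatorial, so the transition state carries no extra strain.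

Step 10
Reactants: 14 ε-ring C15 ester
Product: 15 (2E,4E)-5-[(1R,4R)-4-(tert-butyldimethylsilyloxy)-2,6,6-trimethylcyclohex-2-en-1-yl]-3-methylpenta-2,4-dien-1-ol
Conditions: i-Bu2AlH, CH2Cl2, −78 °C; aq. KNaC4H4O6
Reagents that add atoms: none
Why: i-Bu2AlH reduces the conjugated ester to the primary allylic alcohol by 1,2-hydride addition at low temperature without disturbing the silyl ether or the doubly allylic C6' hydrogen.

Step 11
Reactants: 15 ε-ring C15 allylic alcohol
Product: 17 (2E,4E)-1-bromo-5-[(1R,4R)-4-(tert-butyldimethylsilyloxy)-2,6,6-trimethylcyclohex-2-en-1-yl]-3-methylpenta-2,4-diene, via allylic mesylate 16 (not isolated)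
Conditions: Ms2O, Et3N, THF, −40 °C; then LiBr, −40 to 0 °C
Reagents that add atoms: lithium bromide, [Li+].[Br-]; methanesulfonic anhydride, CS(=O)(=O)OS(C)(=O)=O (its atoms stay only in 16)
Why: Sulfonylation of the primary allylic alcohol and SN2 exchange of the mesylate with bromide run under basic, chloride-free conditions, so the acid-sensitive allylic silyl ether of the ε-ring is not ionised and the 9'E geometry is kept.

Step 12
Reactants: 17 ε-ring C15 allylic bromide
Product: 18 [(2E,4E)-5-[(1R,4R)-4-(tert-butyldimethylsilyloxy)-2,6,6-trimethylcyclohex-2-en-1-yl]-3-methylpenta-2,4-dien-1-yl]triphenylphosphonium bromide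
Conditions: PPh3, EtOAc, rt, dark
Reagents that add atoms: triphenylphosphine, c1ccc(cc1)P(c1ccccc1)c1ccccc1
Why: SN2 alkylation of triphenylphosphine by the primary allylic bromide gives the phosphonium salt, which separates from the non-polar solvent.

Step 13
Reactants: 18 ε-ring C15 phosphonium bromide; 19 (2E,4E,6E)-2,7-dimethylocta-2,4,6-trienedial (3 equiv)
Product: 21 (2E,4E,6E,8E,10E,12E)-13-[(1R,4R)-4-(tert-butyldimethylsilyloxy)-2,6,6-trimethylcyclohex-2-en-1-yl]-2,7,11-trimethyltrideca-2,4,6,8,10,12-hexaenal (all-E ε-ring C25 aldehyde), via 11'Z isomer 20 (not isolated)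
Conditions: 1,2-epoxybutane, EtOH, 70 °C, Ar, dark; then heptane, 90 °C
Reagents that add atoms: none
Why: Wittig reaction: 1,2-epoxybutane traps HBr to generate the ylide under neutral conditions, the excess of dialdehyde keeps the condensation to one formyl group and forms C11'=C12', and the sterically strained 11'Z isomer relaxes thermally to the all-E aldehyde.

Step 14
Reactants: 9 shared C15 ester
Product: 22 ethyl (2E,4E)-5-[(4S)-4-hydroxy-2,6,6-trimethylcyclohex-1-en-1-yl]-3-methylpenta-2,4-dienoate
Conditions: Bu4NF, THF, rt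
Reagents that add atoms: none
Why: Fluoride cleaves the silyl ether of the β-ring ester, which has no fluoride- or base-sensitive site, to free the homoallylic hydroxyl needed as a directing group.

Step 15
Reactants: 22 3-hydroxy C15 ester
Product: 23 ethyl (2E,4E)-5-[(1S,4R,6R)-4-hydroxy-2,2,6-trimethyl-7-oxabicyclo[4.1.0]heptan-1-yl]-3-methylpenta-2,4-dienoate (epoxide syn to the hydroxyl; carotenoid locants 3R,5R,6S)
Conditions: VO(acac)2 (2 mol %), t-BuOOH (anhydrous), toluene, 0 °C to rt
Reagents that add atoms: tert-butyl hydroperoxide, CC(C)(C)OO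
Why: Hydroxyl-directed epoxidation: the vanadium alkoxide of the homoallylic C3 hydroxyl delivers the peroxide oxygen to its own face of the C5=C6 bond, the only alkene within reach and the most electron-rich one, which sets C5 and C6 syn to the hydroxyl.

Step 16
Reactants: 23 syn epoxy alcohol
Product: 24 ethyl (2E,4E)-3-methyl-5-[(1S,4S,6R)-2,2,6-trimethyl-4-(4-nitrobenzoyloxy)-7-oxabicyclo[4.1.0]heptan-1-yl]penta-2,4-dienoate (ester oxygen anti to the epoxide)
Conditions: 4-nitrobenzoic acid, PPh3, DIAD, THF, 0 °C to rt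
Reagents that add atoms: 4-nitrobenzoic acid, OC(=O)c1ccc(cc1)[N+](=O)[O-]
Why: Mitsunobu reaction: the carboxylate displaces the C3 oxyphosphonium group by SN2 with inversion, placing the C3 oxygen anti to the epoxide as in the target, under neutral conditions that leave the vinyl epoxide closed.

Step 17
Reactants: 24 anti epoxy nitrobenzoate
Product: 25 (2E,4E)-5-[(1S,4S,6R)-4-hydroxy-2,2,6-trimethyl-7-oxabicyclo[4.1.0]heptan-1-yl]-3-methylpenta-2,4-dien-1-ol
Conditions: i-Bu2AlH (5 equiv), CH2Cl2, −78 °C; aq. KNaC4H4O6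
Reagents that add atoms: none
Why: Excess i-Bu2AlH reduces both esters at low temperature, releasing the C3 hydroxyl from the benzoate and turning the dienoate into the primary allylic alcohol, while the tetrasubstituted epoxide is inert to hydride and the tartrate work-up avoids acid.

Step 18
Reactants: 25 anti epoxy diol
Product: 27 (1S,4S,6R)-1-[(1E,3E)-5-bromo-3-methylpenta-1,3-dien-1-yl]-2,2,6-trimethyl-7-oxabicyclo[4.1.0]heptan-4-ol, via allylic mesylate 26 (not isolated)
Conditions: Ms2O (1.05 equiv), 2,4,6-collidine, THF, −40 °C; then LiBr, DMF, 0 °C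
Reagents that add atoms: lithium bromide, [Li+].[Br-]; methanesulfonic anhydride, CS(=O)(=O)OS(C)(=O)=O (its atoms stay only in 26)
Why: The primary allylic hydroxyl is sulfonylated far faster than the hindered secondary ring hydroxyl, and bromide replaces the allylic mesylate by SN2 in the collidine-buffered medium, so no acid reaches the vinyl epoxide.

Step 19
Reactants: 27 epoxy C15 allylic bromide
Product: 28 [(2E,4E)-5-[(1S,4S,6R)-4-hydroxy-2,2,6-trimethyl-7-oxabicyclo[4.1.0]heptan-1-yl]-3-methylpenta-2,4-dien-1-yl]triphenylphosphonium bromide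
Conditions: PPh3, EtOAc, rt, dark
Reagents that add atoms: triphenylphosphine, c1ccc(cc1)P(c1ccccc1)c1ccccc1
Why: SN2 alkylation of triphenylphosphine by the allylic bromide gives the phosphonium salt under neutral conditions, the free secondary hydroxyl being a spectator.

Step 20
Reactants: 21 all-E ε-ring C25 aldehyde; 28 epoxy C15 phosphonium bromide
Product: 30 (3S,5R,6S,3'R,6'R)-3'-(tert-butyldimethylsilyloxy)-5,6-epoxy-5,6-dihydro-β,ε-caroten-3-ol (all-E), via 11Z isomer 29 (not isolated)
Conditions: 1,2-epoxybutane, EtOH, 70 °C, Ar, dark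
Reagents that add atoms: none
Why: Wittig reaction under the same neutral conditions forms C11=C12 and completes the C40 chain, the free C3 hydroxyl and the epoxide being tolerated, and continued heating converts the strained 11Z isomer into the all-E polyene.

Step 21
Reactants: 30 C40 epoxy alcohol silyl ether
Product: 31 (3S,5R,6S,3'R,6'R)-5,6-epoxy-5,6-dihydro-β,ε-carotene-3,3'-diol (lutein 5,6-epoxide)
Conditions: Bu4NF, THF, 0 °C to rt, Ar, dark
Reagents that add atoms: none
Why: Fluoride removes the allylic silyl ether under basic, acid-free conditions to which the 5,6-epoxide and the polyene are stable.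

Step 22
Reactants: 31 lutein 5,6-epoxide; 32 palmitoyl chloride (hexadecanoyl chloride, 2.5 equiv)
Product: 33 (3S,5R,6S,3'R,6'R)-5,6-epoxy-5,6-dihydro-β,ε-carotene-3,3'-diyl dihexadecanoate (lutein 5,6-epoxide dipalmitate)
Conditions: pyridine, DMAP (cat.), CH2Cl2, 0 °C to rt, Ar, dark
Reagents that add atoms: none
Why: Acylation of both secondary hydroxyls with the acid chloride under pyridine and DMAP catalysis (nucleophilic acyl substitution) proceeds with retention at C3 and C3', and the excess base keeps the medium free of acid that would rearrange the 5,6-epoxide to the furanoid 5,8-oxide.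

**Compound list**

1 | ketoisophorone (2,6,6-trimethylcyclohex-2-ene-1,4-dione) | CC1=CC(=O)CC(C)(C)C1=O | starting material
2 | (4R)-4-hydroxy-2,6,6-trimethylcyclohex-2-en-1-one | CC1=C[C@H](O)CC(C)(C)C1=O | intermediate
3 | (4R)-4-(tert-butyldimethylsilyloxy)-2,6,6-trimethylcyclohex-2-en-1-one | CC1=C[C@H](O[Si](C)(C)C(C)(C)C)CC(C)(C)C1=O | intermediate
4 | (4S)-4-(tert-butyldimethylsilyloxy)-2,2,6-trimethylcyclohexan-1-one, both C6 epimers | CC1C[C@H](O[Si](C)(C)C(C)(C)C)CC(C)(C)C1=O | intermediate
5 | (4S)-4-(tert-butyldimethylsilyloxy)-2,6,6-trimethylcyclohex-1-en-1-yl trifluoromethanesulfonate | O=S(=O)(OC1=C(C)C[C@H](O[Si](C)(C)C(C)(C)C)CC1(C)C)C(F)(F)F | intermediate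
6 | methyl vinyl ketone | C=CC(C)=O | starting material
7 | (3E)-4-[(4S)-4-(tert-butyldimethylsilyloxy)-2,6,6-trimethylcyclohex-1-en-1-yl]but-3-en-2-one | CC(=O)/C=C/C1=C(C)C[C@H](O[Si](C)(C)C(C)(C)C)CC1(C)C | intermediate
8 | triethyl phosphonoacetate | CCOC(=O)CP(=O)(OCC)OCC | starting material
9 | ethyl (2E,4E)-5-[(4S)-4-(tert-butyldimethylsilyloxy)-2,6,6-trimethylcyclohex-1-en-1-yl]-3-methylpenta-2,4-dienoate | CCOC(=O)/C=C(C)/C=C/C1=C(C)C[C@H](O[Si](C)(C)C(C)(C)C)CC1(C)C | intermediate
10 | ethyl (2E,4E)-5-[(4R)-4-(tert-butyldimethylsilyloxy)-2,6,6-trimethyl-3-oxocyclohex-1-en-1-yl]-3-methylpenta-2,4-dienoate | CCOC(=O)/C=C(C)/C=C/C1=C(C)C(=O)[C@H](O[Si](C)(C)C(C)(C)C)CC1(C)C | intermediate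
11 | ethyl (2E,4E)-5-[(3R,4R)-4-(tert-butyldimethylsilyloxy)-3-hydroxy-2,6,6-trimethylcyclohex-1-en-1-yl]-3-methylpenta-2,4-dienoate (3,4-trans) | CCOC(=O)/C=C(C)/C=C/C1=C(C)[C@@H](O)[C@H](O[Si](C)(C)C(C)(C)C)CC1(C)C | intermediate
12 | ethyl (2E,4E)-5-[(3S,4R)-4-(tert-butyldimethylsilyloxy)-3-[1-(2-nitrophenylsulfonyl)hydrazinyl]-2,6,6-trimethylcyclohex-1-en-1-yl]-3-methylpenta-2,4-dienoate (3,4-cis) | CCOC(=O)/C=C(C)/C=C/C1=C(C)[C@H](N(N)S(=O)(=O)c2ccccc2[N+](=O)[O-])[C@H](O[Si](C)(C)C(C)(C)C)CC1(C)C | intermediate (not isolated)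
13 | ethyl (2E,4E)-5-[(3S,4R)-4-(tert-butyldimethylsilyloxy)-3-diazenyl-2,6,6-trimethylcyclohex-1-en-1-yl]-3-methylpenta-2,4-dienoate | CCOC(=O)/C=C(C)/C=C/C1=C(C)[C@H](N=N)[C@H](O[Si](C)(C)C(C)(C)C)CC1(C)C | intermediate (not isolated)
14 | ethyl (2E,4E)-5-[(1R,4R)-4-(tert-butyldimethylsilyloxy)-2,6,6-trimethylcyclohex-2-en-1-yl]-3-methylpenta-2,4-dienoate | CCOC(=O)/C=C(C)/C=C/[C@H]1C(C)=C[C@H](O[Si](C)(C)C(C)(C)C)CC1(C)C | intermediate
15 | (2E,4E)-5-[(1R,4R)-4-(tert-butyldimethylsilyloxy)-2,6,6-trimethylcyclohex-2-en-1-yl]-3-methylpenta-2,4-dien-1-ol | OC/C=C(C)/C=C/[C@H]1C(C)=C[C@H](O[Si](C)(C)C(C)(C)C)CC1(C)C | intermediate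
16 | methanesulfonate of 15 | CS(=O)(=O)OC/C=C(C)/C=C/[C@H]1C(C)=C[C@H](O[Si](C)(C)C(C)(C)C)CC1(C)C | intermediate (not isolated)
17 | (2E,4E)-1-bromo-5-[(1R,4R)-4-(tert-butyldimethylsilyloxy)-2,6,6-trimethylcyclohex-2-en-1-yl]-3-methylpenta-2,4-diene | BrC/C=C(C)/C=C/[C@H]1C(C)=C[C@H](O[Si](C)(C)C(C)(C)C)CC1(C)C | intermediate
18 | [(2E,4E)-5-[(1R,4R)-4-(tert-butyldimethylsilyloxy)-2,6,6-trimethylcyclohex-2-en-1-yl]-3-methylpenta-2,4-dien-1-yl]triphenylphosphonium bromide | C(/C=C(C)/C=C/[C@H]1C(C)=C[C@H](O[Si](C)(C)C(C)(C)C)CC1(C)C)[P+](c1ccccc1)(c1ccccc1)c1ccccc1.[Br-] | intermediate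
19 | (2E,4E,6E)-2,7-dimethylocta-2,4,6-trienedial | O=C/C(C)=C/C=C/C=C(C)/C=O | starting material
20 | (8Z) isomer of 21 (11'Z in carotenoid locants) | O=C/C(C)=C/C=C/C=C(C)/C=C\C=C(C)\C=C\[C@H]1C(C)=C[C@H](O[Si](C)(C)C(C)(C)C)CC1(C)C | intermediate (not isolated)
21 | (2E,4E,6E,8E,10E,12E)-13-[(1R,4R)-4-(tert-butyldimethylsilyloxy)-2,6,6-trimethylcyclohex-2-en-1-yl]-2,7,11-trimethyltrideca-2,4,6,8,10,12-hexaenal | O=C/C(C)=C/C=C/C=C(C)/C=C/C=C(C)/C=C/[C@H]1C(C)=C[C@H](O[Si](C)(C)C(C)(C)C)CC1(C)C | intermediate
22 | ethyl (2E,4E)-5-[(4S)-4-hydroxy-2,6,6-trimethylcyclohex-1-en-1-yl]-3-methylpenta-2,4-dienoate | CCOC(=O)/C=C(C)/C=C/C1=C(C)C[C@H](O)CC1(C)C | intermediate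
23 | ethyl (2E,4E)-5-[(1S,4R,6R)-4-hydroxy-2,2,6-trimethyl-7-oxabicyclo[4.1.0]heptan-1-yl]-3-methylpenta-2,4-dienoate (epoxide syn to OH) | O[C@@H]1CC(C)(C)[C@]2(/C=C/C(C)=C/C(=O)OCC)O[C@]2(C)C1 | intermediate
24 | ethyl (2E,4E)-3-methyl-5-[(1S,4S,6R)-2,2,6-trimethyl-4-(4-nitrobenzoyloxy)-7-oxabicyclo[4.1.0]heptan-1-yl]penta-2,4-dienoate | O=C(O[C@H]1CC(C)(C)[C@]2(/C=C/C(C)=C/C(=O)OCC)O[C@]2(C)C1)c1ccc(cc1)[N+](=O)[O-] | intermediate
25 | (2E,4E)-5-[(1S,4S,6R)-4-hydroxy-2,2,6-trimethyl-7-oxabicyclo[4.1.0]heptan-1-yl]-3-methylpenta-2,4-dien-1-ol | O[C@H]1CC(C)(C)[C@]2(/C=C/C(C)=C/CO)O[C@]2(C)C1 | intermediate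
26 | primary methanesulfonate of 25 | O[C@H]1CC(C)(C)[C@]2(/C=C/C(C)=C/COS(C)(=O)=O)O[C@]2(C)C1 | intermediate (not isolated)
27 | (1S,4S,6R)-1-[(1E,3E)-5-bromo-3-methylpenta-1,3-dien-1-yl]-2,2,6-trimethyl-7-oxabicyclo[4.1.0]heptan-4-ol | O[C@H]1CC(C)(C)[C@]2(/C=C/C(C)=C/CBr)O[C@]2(C)C1 | intermediate
28 | [(2E,4E)-5-[(1S,4S,6R)-4-hydroxy-2,2,6-trimethyl-7-oxabicyclo[4.1.0]heptan-1-yl]-3-methylpenta-2,4-dien-1-yl]triphenylphosphonium bromide | O[C@H]1CC(C)(C)[C@]2(/C=C/C(C)=C/C[P+](c3ccccc3)(c3ccccc3)c3ccccc3)O[C@]2(C)C1.[Br-] | intermediate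
29 | 11Z isomer of 30 | O[C@H]1CC(C)(C)[C@]2(\C=C\C(C)=C\C=C/C(C)=C/C=C/C=C(C)/C=C/C=C(C)/C=C/[C@H]3C(C)=C[C@H](O[Si](C)(C)C(C)(C)C)CC3(C)C)O[C@]2(C)C1 | intermediate (not isolated)
30 | (3S,5R,6S,3'R,6'R)-3'-(tert-butyldimethylsilyloxy)-5,6-epoxy-5,6-dihydro-β,ε-caroten-3-ol, all-E | O[C@H]1CC(C)(C)[C@]2(/C=C/C(C)=C/C=C/C(C)=C/C=C/C=C(C)/C=C/C=C(C)/C=C/[C@H]3C(C)=C[C@H](O[Si](C)(C)C(C)(C)C)CC3(C)C)O[C@]2(C)C1 | intermediate
31 | (3S,5R,6S,3'R,6'R)-5,6-epoxy-5,6-dihydro-β,ε-carotene-3,3'-diol (lutein 5,6-epoxide) | O[C@H]1CC(C)(C)[C@]2(/C=C/C(C)=C/C=C/C(C)=C/C=C/C=C(C)/C=C/C=C(C)/C=C/[C@H]3C(C)=C[C@H](O)CC3(C)C)O[C@]2(C)C1 | intermediate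
32 | palmitoyl chloride (hexadecanoyl chloride) | CCCCCCCCCCCCCCCC(=O)Cl | starting material
33 | lutein 5,6-epoxide dipalmitate, (3S,5R,6S,3'R,6'R) | CCCCCCCCCCCCCCCC(=O)O[C@H]1CC(C)(C)[C@]2(/C=C/C(C)=C/C=C/C(C)=C/C=C/C=C(C)/C=C/C=C(C)/C=C/[C@H]3C(C)=C[C@H](OC(=O)CCCCCCCCCCCCCCC)CC3(C)C)O[C@]2(C)C1 | target

**Step count and risks**

Total step count: 22. Longest linear sequence: 16 steps (steps 1–13, then 20–22).

Steps most likely to fail:

1. Step 9. The hindered C4 oxyphosphonium may be displaced too slowly, so that ionisation, SN2' attack or thermal decay of the hydrazide takes over and the regio- and stereocontrol of the hydrogen delivery is lost. Fallback: alcohol 11 is formylated (formic acetic anhydride, pyridine) to the C4 formate ester F1. With Pd(OAc)2 and n-Bu3P in dioxane this ionises with inversion to a π-allyl complex of divalent palladium, whose formate ligand loses CO2 and passes hydride from the metal face to the more substituted terminus C6 (palladium-catalysed formate reduction with allylic transposition). Palladium sits cis to the C3 oxygen, so the hydrogen again arrives cis to it and the route is rejoined at 14.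

2. Step 7. The C–H oxidation may stall next to the silyloxy group or attack the chain methyl groups and the polyene, giving poor site selectivity or over-oxidation. Fallback: 9 is treated with N-bromosuccinimide (NaHCO3, CH2Cl2, 0 °C) to give the C4 allylic bromide F2. Aqueous acetone with NaHCO3 hydrolyses it through the allylic cation to the C4 alcohol epimer mixture F3, and MnO2 oxidises this mixture to ketone 10, where the route is rejoined so that the Luche step still sets C4.

3. Step 5. Oxidative addition and insertion at the tetrasubstituted triflate may be slow, so that reduction or hydrolysis of the triflate and conjugate reduction of the enone compete. Fallback: the chain is attached by Stille coupling instead of alkene insertion. Triflate 5 and (E)-4-(tributylstannyl)but-3-en-2-ol (Pd2(dba)3, AsPh3, N-methylpyrrolidone, 60 °C) give the dienol F4 (3-silyloxy-β-ionol, carbinol epimers), and MnO2 oxidation of this allylic alcohol returns to dienone 7.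

**Further compounds**

F1 | step 9 | C4 formate ester of 11, ethyl (2E,4E)-5-[(3R,4R)-4-(tert-butyldimethylsilyloxy)-3-(formyloxy)-2,6,6-trimethylcyclohex-1-en-1-yl]-3-methylpenta-2,4-dienoate | CCOC(=O)/C=C(C)/C=C/C1=C(C)[C@@H](OC=O)[C@H](O[Si](C)(C)C(C)(C)C)CC1(C)C
F2 | step 7 | C4 allylic bromide of 9 (C4 epimers) | CCOC(=O)/C=C(C)/C=C/C1=C(C)C(Br)[C@H](O[Si](C)(C)C(C)(C)C)CC1(C)C
F3 | step 7 | C4 alcohol epimer mixture (11 and its C4 epimer) | CCOC(=O)/C=C(C)/C=C/C1=C(C)C(O)[C@H](O[Si](C)(C)C(C)(C)C)CC1(C)C
F4 | step 5 | (3E)-4-[(4S)-4-(tert-butyldimethylsilyloxy)-2,6,6-trimethylcyclohex-1-en-1-yl]but-3-en-2-ol (carbinol epimers) | CC(O)/C=C/C1=C(C)C[C@H](O[Si](C)(C)C(C)(C)C)CC1(C)C
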